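Lindenane numbering is used for all ring positions (C1–C15; ring A = C1, C3, C4, C5, C10; ring B = C5–C10). Compound numbers refer to the list after the steps.

## The problem

Compound 21 is the C2-symmetric head-to-head dimer of the lindenane dienolide 20 (chloranthalactone A). The C8=C9 enol-lactone alkenes of two molecules are joined through C8–C8′ and C9–C9′ into a cis–anti–cis cyclobutane, each half reacting on the face anti to its C14 methyl. Each half is a compact 3/5/6/5 array: a cyclopropane (C1–C2–C3) cis-fused to cyclopentane ring A, ring A trans-fused to ring B at C5–C10, and an α-methyl-γ-alkylidene butenolide on C7/C8. Four stereocentres (C1, C3, C5, C10) must be in place before dimerisation, and C8 and C9 arise in it. The quaternary C10 carries a methyl group and the cyclopropane carbon C1, two substituents of similar size, so C10 cannot be relied on to direct C5, whereas a substituent on C5 can send a reagent to the opposite face of C10. The cyclopropane methylene C2 lies on the same face as C14, which with the trans ring fusion forces the less favourable chair-like bicyclo[3.1.0]hexane, so neither sterics nor thermodynamics helps at C1/C3. The C4=C15 methylene is part of a vinylcyclopropane that ionises to a cyclopropylcarbinyl cation under acid, and the cross-conjugated enol lactone is labile to base, nucleophiles and light, so both must arrive late. The key step is possible because C3 is bonded to C4 and C4 carries both C15 and C5: a 1-bromovinyl group on C5 and a plain cyclopropyl group on C10 put palladium on C4 within reach of a cyclopropyl C–H, so forming C3–C4 closes ring A with the methylene already in place.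

## Retrosynthesis

**21 ⇒ 20.** The cyclobutane bonds C8–C8′ and C9–C9′ are cut together. This is the only cut that uses the symmetry; cutting one bond would mean a stepwise union of two fully elaborated, sensitive halves. Compound 20 has half the atoms and four of the stereocentres of each half. The forward [2+2] photodimerisation must be head-to-head and engage both molecules on the face anti to C14.

**20 ⇒ 18 ⇒ 15 + 16.** The butenolide is cut at O–C12 and C7–C11, returning the C8 ketone 15 and ethyl pyruvate 16 by way of aldol adduct 18. Building the lactone on a ketone is preferred to carrying an enol lactone through the metal-catalysed ring closure under carbonate at high temperature. Ketone 15 is a 12-carbon tricycle whose only heteroatom function is C8=O. The forward steps need enolisation towards C7 only (C9 is neopentylic) and a dehydrative enol lactonisation that spares the vinylcyclopropane.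

**15 ⇒ 14.** No skeletal bond is cut; the C8 carbonyl is masked as a dioxolane. Ketal 14 differs from 15 only in this group, which keeps enolate chemistry out of the ring closure. Its removal must be mild.

**14 ⇒ 13 (key disconnection).** The C3–C4 bond is cut, opening ring A to bromide 13. The neighbouring cuts at C1–C2/C2–C3 mean cyclopropanating a ring A alkene, which delivers CH2 to the less hindered face, anti to C14, and so gives the wrong isomer. The chosen cut removes a ring and two stereocentres (C1, C3) and leaves a cyclopropyl group that can be bought. Compound 13 is a monocyclic ketal with only C5 and C10 stereogenic. The forward reaction must metalate a cyclopropyl CH2 in preference to the C14 methyl, and of the two CH2 groups the one whose closure leaves C2 syn to C14.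

**13 ⇒ 11 ⇒ 10.** The C4–Br bond is traced to the acetyl group of methyl ketone 10 through trisylhydrazone 11. A terminal-alkyne route would need extra carbon-level adjustments. The forward Shapiro bromination must form the alkenyl anion towards C15 and leave the C5–H alone.

**10 ⇒ 8 ⇒ 7.** The acetyl group is the ozonolysis product of an isopropenyl group, and the dioxolane of 8 comes from ketone 7. Ketalising before ozonolysis avoids differentiating two ketones.

**7 ⇒ 6 ⇒ 4.** The 3,3,4-trisubstituted cyclohexanone 7 is a ring-opened pinane. Rejoining C7 to the carbon that becomes C4 gives bicyclo[3.1.1]heptanone 4, reached forward through tertiary iodide 6. This turns the trans C5/C10 relation of a flexible ring into a facial question on a rigid bicycle. The forward cleavage must break only the cyclobutane bond α to the carbonyl and spare the cyclopropane.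

**4 ⇒ 1 + 2.** The C10–C1 bond is cut: conjugate addition of cyclopropylmagnesium bromide 2 to (1R,5R)-(+)-verbenone 1. The gem-dimethyl bridge directs the nucleophile, so the configured bridgehead (C5) controls the quaternary C10, and the chiral pool supplies the absolute configuration. A cycloaddition of a β,β-disubstituted enone would have to create the quaternary centre enantioselectively, for which there is little precedent. Verbenone already holds C5–C10, C14, the C8 oxygen and the two-carbon unit at C5.

## Roads not taken

**Alternative 1:** The C9–C10 and C9′–C10′ bonds are cut, with C9–C9′ present from the start in the succinate diester A1 of an enantiopure 4-methylbicyclo[3.1.0]hex-3-en-2-ol. Its bis(silyl ketene acetal) would undergo two Ireland–Claisen rearrangements to diacid A2. Merits: the symmetry is used in two directions, the quaternary C10 and the C9 centres come from suprafacial chirality transfer, and the central cyclobutane bond is fixed before any ring exists. In that last respect it is better than the chosen plan, which depends on the regio- and facial course of a late photodimerisation. Weak points: no ring closes; the geometry of both ketene acetals of a succinate must be controlled to fix C9 and C9′; the cyclopropylcarbinyl allylic ester ionises easily. After A2, both rings B, both butenolides, the C8–C8′ bond, the C5–C6 bonds and both exocyclic methylenes (starting from C4=C5 alkenes) are still to be made. The chosen plan is far shorter and ends with a dimerisation that follows the monomer's own steric bias.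

**Alternative 2:** In each half C7–C8, C11–C12 and C12–O are cut. The trans-3,4-disubstituted cyclobutane-1,2-dione A3, carrying two ring A units with but-2-ynyl groups on C5, would be treated with Ru3(CO)12 (or Mo(CO)6) under CO. Each alkyne, one ketone and CO would combine in a hetero-Pauson–Khand annulation to give bis-ketal A4. Merits: six bonds, both rings B and both butenolides in one operation, with the cyclobutane stereochemistry fixed beforehand. On convergence it is better than the chosen plan. Weak points: a cyclobutane-1,2-dione under metal carbonyls at high temperature can decarbonylate or open. Ketone–alkyne–CO couplings are established for forming five-membered carbocycles, not a six-membered ring B. Two oxygen-bearing quaternary centres (C8, C8′) need facial control. A3 is itself a hard target, and A4 still needs deketalisation and double methylenation of hindered cyclopropyl ketones. The chosen plan offers a simple monocyclic substrate and a short end game.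

**Alternative 3:** The C1–C3 bond is cut. Buffered solvolysis of the 1β-mesylate A5 of a trans-eudesm-3-ene (hexafluoroisopropanol, 2,6-lutidine) would let the C3=C4 alkene displace the sulfonate and, after loss of a C15 proton, give tricycle A6. Merits: backside displacement fixes the cyclopropane face stereospecifically (1β leaving group, C2 syn to C14). The chosen plan has to obtain this from catalyst control, so here the alternative is better. Eudesmane precursors are also easy to make. Weak points: the cyclohex-3-enyl to bicyclo[3.1.0]hexyl direction runs against the usual ring-expanding course of cyclopropylcarbinyl cations. The C4 cation partitions between loss of H15, loss of H5, solvent capture and reversal. The product vinylcyclopropane is exposed to the ionising medium that formed it. The oxygen sits on C7, so the butenolide would need a later C8 oxidation. Both roads go beyond known chemistry at the key step. The chosen plan closes the ring under basic, non-ionising conditions and has the C8 oxygen in place from the start.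

Key step: step 8

Remark on the chemistry: the target is read as the homodimer of (1R,3S,5S,10S)-configured 20. Compound 1 is assumed to be of high enantiomeric purity. The (R,R) ligand written in step 8 stands for whichever enantiomer proves matched to 13; this cannot be deduced on paper.

## Steps

Step 1
Reactants: 1 (1R,5R)-(+)-verbenone; 2 cyclopropylmagnesium bromide
Product: 4 (1R,4S,5S)-4-cyclopropyl-4,6,6-trimethylbicyclo[3.1.1]heptan-2-one (cyclopropyl anti to the gem-dimethyl bridge), via trimethylsilyl enol ether 3 (not isolated)
Conditions: c-C3H5MgBr (2 equiv), CuBr·SMe2 (20 mol %), Me3SiCl, THF, −40 → 0 °C; then 1 M HCl, rt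
Reagents that add atoms: none
Why: Copper-catalysed conjugate addition of a Grignard reagent, accelerated by Me3SiCl; the gem-dimethyl bridge shields one face of the enone, so cyclopropyl enters from the methylene-bridge side and sets the quaternary centre (future C10) with cyclopropyl anti to the carbon that becomes C4; acid work-up hydrolyses 3.

Step 2
Reactants: 4 (1R,4S,5S)-4-cyclopropyl-4,6,6-trimethylbicyclo[3.1.1]heptan-2-one
Product: 6 (3S,4R)-3-cyclopropyl-4-(2-iodopropan-2-yl)-3-methylcyclohexan-1-one, via silyl enol ether iodide 5 (not isolated)
Conditions: Me3SiCl, NaI, MeCN, 0 °C → rt; then aq. NaHCO3/Na2S2O3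
Reagents that add atoms: iodotrimethylsilane (formed in the flask from Me3SiCl and NaI), C[Si](C)(C)I
Why: Lewis-acid-induced cyclobutane fragmentation of a pinane ketone: O-silylation, heterolysis of the strained bond between the α-bridgehead and the gem-dimethyl carbon, capture of the tertiary cation by iodide and hydrolysis of enol ether 5; the two stereocentres are untouched, so the side chain on C5 ends trans to cyclopropyl.

Step 3
Reactants: 6 (3S,4R)-3-cyclopropyl-4-(2-iodopropan-2-yl)-3-methylcyclohexan-1-one
Product: 7 (3S,4S)-3-cyclopropyl-3-methyl-4-(prop-1-en-2-yl)cyclohexan-1-one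
Conditions: KOt-Bu, THF, 0 °C
Reagents that add atoms: none
Why: E2 dehydroiodination with a bulky base; Hofmann-type removal of a methyl proton should be preferred over the single ring C–H, which is flanked by the quaternary centre, giving the isopropenyl group.

Step 4
Reactants: 7 (3S,4S)-3-cyclopropyl-3-methyl-4-(prop-1-en-2-yl)cyclohexan-1-one
Product: 8 (7S,8S)-7-cyclopropyl-7-methyl-8-(prop-1-en-2-yl)-1,4-dioxaspiro[4.5]decane
Conditions: HOCH2CH2OH, PPTS (cat.), benzene, reflux (Dean–Stark)
Reagents that add atoms: ethylene glycol, OCCO
Why: Acid-catalysed ketalisation of an unhindered cyclohexanone with azeotropic removal of water; the weak acid should leave the isopropenyl group in place, and the dioxolane protects C8 through the ozonolysis, organolithium and palladium steps.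

Step 5
Reactants: 8 (7S,8S)-7-cyclopropyl-7-methyl-8-(prop-1-en-2-yl)-1,4-dioxaspiro[4.5]decane
Product: 10 1-[(7S,8R)-7-cyclopropyl-7-methyl-1,4-dioxaspiro[4.5]decan-8-yl]ethan-1-one, via ozonide 9 (not isolated)
Conditions: O3, CH2Cl2, −78 °C; then PPh3, −78 °C → rt
Reagents that add atoms: ozone, [O-][O+]=O
Why: Ozonolysis of a 1,1-disubstituted alkene with reductive work-up; cyclopropane and ketal are inert, and the neutral conditions keep the now enolisable C5 centre.

Step 6
Reactants: 10 1-[(7S,8R)-7-cyclopropyl-7-methyl-1,4-dioxaspiro[4.5]decan-8-yl]ethan-1-one
Product: 11 N′-{(1E)-1-[(7S,8R)-7-cyclopropyl-7-methyl-1,4-dioxaspiro[4.5]decan-8-yl]ethylidene}-2,4,6-tri(propan-2-yl)benzenesulfonohydrazide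
Conditions: 2,4,6-(i-Pr)3C6H2SO2NHNH2, PPTS (cat.), THF, rt
Reagents that add atoms: 2,4,6-tri(propan-2-yl)benzenesulfonohydrazide, CC(C)c1cc(C(C)C)c(S(=O)(=O)NN)c(C(C)C)c1
Why: Condensation of a ketone with an arenesulfonyl hydrazide; the E isomer, with the sulfonamide syn to the methyl group, should dominate for steric reasons and prepares the regiochemistry of step 7.

Step 7
Reactants: 11 trisylhydrazone of 10
Product: 13 (7S,8R)-8-(1-bromoethenyl)-7-cyclopropyl-7-methyl-1,4-dioxaspiro[4.5]decane, via alkenyllithium 12 (not isolated)
Conditions: n-BuLi (2.2 equiv), TMEDA, THF, −78 → 0 °C; then BrCH2CH2Br, −78 °C → rt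
Reagents that add atoms: 1,2-dibromoethane, BrCCBr
Why: Shapiro reaction: the dianion forms at the methyl group syn to the sulfonamide and loses sulfinate and N2 to give alkenyllithium 12, which 1,2-dibromoethane brominates; because deprotonation occurs only at the methyl group, the C5 stereocentre is never enolised.

Step 8
Reactants: 13 (7S,8R)-8-(1-bromoethenyl)-7-cyclopropyl-7-methyl-1,4-dioxaspiro[4.5]decane
Product: 14 (1R,3S,5S,10S)-8,8-(ethylenedioxy)-11,12,13-trinorlind-4(15)-ene (lindenane tricycle: C2 syn to C14; H1, H3 and H5 anti to C14; trans A/B fusion)
Conditions: Pd(OAc)2 (10 mol %), (R,R)-TADDOL-derived N,N-dimethylphosphoramidite (20 mol %), t-BuCO2H (30 mol %), Cs2CO3 (1.5 equiv), mesitylene, 130 °C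
Reagents that add atoms: none
Why: Proposed new method: zerovalent palladium inserts into the C4–Br bond, bromide is exchanged for pivalate, a carboxylate-assisted concerted metalation–deprotonation of a cyclopropyl CH2 gives a six-membered palladacycle (Pd, C4, C5, C10, C1, C3), and C(sp2)–C(sp3) reductive elimination forms C3–C4; the closest known reactions are intramolecular C(sp3)–H arylations and alkenylations of aryl and alkenyl bromides under zerovalent-palladium/pivalate catalysis, including enantioselective arylation of cyclopropyl CH2 groups, but an all-carbon-tethered 1-bromovinyl/cyclopropyl pair closing a bicyclo[3.1.0]hexane has not been shown. Ring A closes as a five-membered carbocycle by reductive elimination from that palladacycle, and its fusion to ring B is trans because bromovinyl and cyclopropyl are already trans on C5 and C10. At C3 the new bond must be cis to the C1–C10 bond, since only a cis C–H can reach palladium, so the cyclopropane is cis-fused. The configuration at C1 is decided by which of the two diastereotopic CH2 groups is metalated; the wanted one (C2 syn to C14) leads to the more strained tricycle, so the choice is placed under catalyst control with a bulky chiral phosphoramidite of the kind that distinguishes the two CH2 groups of a cyclopropyl ring, used in its matched sense. Selectivity over the C14 methyl (five-membered palladacycle, leading to a methylenecyclobutane) rests on the higher acidity of cyclopropyl C–H bonds and on the much easier reductive elimination to a five-membered ring. The dioxolane keeps C8 out of enolate chemistry under carbonate at 130 °C.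

Step 9
Reactants: 14 lindenane tricycle dioxolane
Product: 15 (1R,3S,5S,10S)-11,12,13-trinorlind-4(15)-en-8-one
Conditions: PPTS, acetone–H2O (10:1), 50 °C
Reagents that add atoms: water, O
Why: Acid-catalysed ketal hydrolysis; a weak pyridinium acid is used because the vinylcyclopropane would ionise under strong acid.

Step 10
Reactants: 15 (1R,3S,5S,10S)-11,12,13-trinorlind-4(15)-en-8-one; 16 ethyl pyruvate
Product: 18 ethyl 2-hydroxy-2-[(1R,3S,5S,10S)-8-oxo-11,12,13-trinorlind-4(15)-en-7-yl]propanoate (mixture at C7 and C11), via lithium enolate 17 (not isolated)
Conditions: LiN(i-Pr)2, THF, −78 °C; ethyl pyruvate, −78 °C; AcOH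
Reagents that add atoms: none
Why: Kinetic deprotonation takes place at C7 because C9 is neopentylic beside the quaternary C10; aldol addition of enolate 17 to the ketone carbonyl of the pyruvate follows, and both new centres (C7, C11) become sp2 in step 11, so the mixture is used as such.

Step 11
Reactants: 18 aldol adduct
Product: 20 chloranthalactone A, (1R,3S,5S,10S)-lindena-4(15),7(11),8-trien-12,8-olide, via alkylidene keto ester 19 (not isolated)
Conditions: TsOH·H2O (cat.), toluene, 90 °C, 4 Å MS
Reagents that add atoms: none
Why: Acid-catalysed dehydration of the β-hydroxy ketone to alkylidene keto ester 19, enolisation of C8 towards C9 and enol lactonisation onto the cis ester with loss of ethanol give the γ-alkylidene butenolide; no stereocentre is formed.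

Step 12
Reactants: 20 chloranthalactone A (two molecules)
Product: 21 target: head-to-head, anti, cis–anti–cis cyclobutane dimer of 20 (bonds C8–C8′ and C9–C9′)
Conditions: hν (medium-pressure Hg lamp, Pyrex filter), degassed hexane, rt
Reagents that add atoms: none
Why: [2+2] photodimerisation of the C8=C9 enol-lactone alkene; bonding C9 to C9′ first leaves radicals at C8 and C8′ stabilised by oxygen and the unsaturated lactone, which accounts for head-to-head union, and each alkene should add suprafacially on its face anti to C14 with the two halves anti to each other, which sets C8 and C9 in both halves.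

## Compound list

1 | (1R,5R)-(+)-verbenone, (1R,5R)-4,6,6-trimethylbicyclo[3.1.1]hept-3-en-2-one | CC1=CC(=O)[C@@H]2C[C@H]1C2(C)C | starting material
2 | cyclopropylmagnesium bromide | Br[Mg]C1CC1 | starting material
3 | {[(1R,4S,5S)-4-cyclopropyl-4,6,6-trimethylbicyclo[3.1.1]hept-2-en-2-yl]oxy}trimethylsilane | C[C@@]1(C3CC3)C=C(O[Si](C)(C)C)[C@@H]2C[C@H]1C2(C)C | intermediate (not isolated)
4 | (1R,4S,5S)-4-cyclopropyl-4,6,6-trimethylbicyclo[3.1.1]heptan-2-one | C[C@@]1(C3CC3)CC(=O)[C@@H]2C[C@H]1C2(C)C | intermediate
5 | {[(4R,5S)-5-cyclopropyl-4-(2-iodopropan-2-yl)-5-methylcyclohex-1-en-1-yl]oxy}trimethylsilane | CC(C)(I)[C@@H]1CC=C(O[Si](C)(C)C)C[C@@]1(C)C1CC1 | intermediate (not isolated)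
6 | (3S,4R)-3-cyclopropyl-4-(2-iodopropan-2-yl)-3-methylcyclohexan-1-one | CC(C)(I)[C@@H]1CCC(=O)C[C@@]1(C)C1CC1 | intermediate
7 | (3S,4S)-3-cyclopropyl-3-methyl-4-(prop-1-en-2-yl)cyclohexan-1-one | CC(=C)[C@@H]1CCC(=O)C[C@@]1(C)C1CC1 | intermediate
8 | (7S,8S)-7-cyclopropyl-7-methyl-8-(prop-1-en-2-yl)-1,4-dioxaspiro[4.5]decane | CC(=C)[C@@H]1CCC2(OCCO2)C[C@@]1(C)C1CC1 | intermediate
9 | ozonide of 8: 8-(3-methyl-1,2,4-trioxolan-3-yl) analogue of 8 (mixture at the trioxolane carbon) | CC1(OCOO1)[C@@H]2CCC3(OCCO3)C[C@@]2(C)C2CC2 | intermediate (not isolated)
10 | 1-[(7S,8R)-7-cyclopropyl-7-methyl-1,4-dioxaspiro[4.5]decan-8-yl]ethan-1-one | CC(=O)[C@@H]1CCC2(OCCO2)C[C@@]1(C)C1CC1 | intermediate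
11 | (E)-2,4,6-tri(propan-2-yl)benzenesulfonyl hydrazone of 10 | C/C(=N\NS(=O)(=O)c1c(C(C)C)cc(C(C)C)cc1C(C)C)[C@@H]1CCC2(OCCO2)C[C@@]1(C)C1CC1 | intermediate
12 | alkenyllithium: 13 with Li in place of Br | [Li]C(=C)[C@@H]1CCC2(OCCO2)C[C@@]1(C)C1CC1 | intermediate (not isolated)
13 | (7S,8R)-8-(1-bromoethenyl)-7-cyclopropyl-7-methyl-1,4-dioxaspiro[4.5]decane | C=C(Br)[C@@H]1CCC2(OCCO2)C[C@@]1(C)C1CC1 | intermediate
14 | (1R,3S,5S,10S)-8,8-(ethylenedioxy)-11,12,13-trinorlind-4(15)-ene | C=C1[C@H]2C[C@H]2[C@@]2(C)[C@H]1CCC3(OCCO3)C2 | intermediate
15 | (1R,3S,5S,10S)-11,12,13-trinorlind-4(15)-en-8-one | C=C1[C@H]2C[C@H]2[C@@]2(C)[C@H]1CCC(=O)C2 | intermediate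
16 | ethyl pyruvate | CCOC(=O)C(C)=O | starting material
17 | lithium C7–C8 enolate of 15 | C=C1[C@H]2C[C@H]2[C@@]2(C)[C@H]1CC=C(O[Li])C2 | intermediate (not isolated)
18 | ethyl 2-hydroxy-2-[(1R,3S,5S,10S)-8-oxo-11,12,13-trinorlind-4(15)-en-7-yl]propanoate (mixture at C7, C11) | C=C1[C@H]2C[C@H]2[C@@]2(C)[C@H]1CC(C(C)(O)C(=O)OCC)C(=O)C2 | intermediate
19 | ethyl 2-[(1R,3S,5S,10S)-8-oxo-11,12,13-trinorlind-4(15)-en-7-ylidene]propanoate (ester cis to C8) | C=C1[C@H]2C[C@H]2[C@@]2(C)[C@H]1C/C(=C(\C)C(=O)OCC)C(=O)C2 | intermediate (not isolated)
20 | chloranthalactone A, (1R,3S,5S,10S)-lindena-4(15),7(11),8-trien-12,8-olide | C=C1[C@H]2C[C@H]2[C@@]2(C)[C@H]1CC1=C(C)C(=O)OC1=C2 | intermediate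
21 | head-to-head, anti, cis–anti–cis [2+2] dimer of 20 through C8=C9 | C=C1[C@H]2C[C@H]2[C@@]2(C)[C@H]1CC1=C(C)C(=O)O[C@]13[C@H]2[C@H]1[C@@]2(C)[C@@H]4C[C@@H]4C(=C)[C@@H]2CC2=C(C)C(=O)O[C@@]213 | target

## Step count and least certain steps

Total: 12 steps. Longest linear sequence: 12 steps (1 → 21).

**Step 8 (key step).** Three things may go wrong. First, poor discrimination between the two cyclopropyl CH2 groups: the wanted closure gives the more strained tricycle, so the substrate may work against the ligand. Second, metalation of the C14 methyl through a five-membered palladacycle. Third, loss of the alkenylpalladium by β-hydride elimination from C5 or by protodebromination at 130 °C. The fallback uses known reaction types, sets out from 1 and returns at 14. Conjugate addition of vinylmagnesium bromide under CuBr·SMe2 catalysis gives the vinyl adduct F1. Cleavage with Me3SiI as in step 2 gives the iodide F2, and KOt-Bu gives the diene ketone F3. Ketalisation as in step 4 gives the dioxolane F4. m-CPBA epoxidises the more electron-rich 1,1-disubstituted alkene to the epoxide F5. Lithium 2,2,6,6-tetramethylpiperidide generates the α-lithiated epoxide, a carbenoid that cyclopropanates the vinyl group on C10 intramolecularly to the tertiary alcohol F6. Dehydration towards the methyl group with the Burgess reagent gives 14. In this route the two bridge methyls of 1 become C3 and C15. The configuration of the epoxide carbon is relayed to the cyclopropane face, so the epimers of F5 would be separated and only the one leading to C2 syn to C14 carried on.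

**Step 2.** The tertiary cation released on cleavage, or adventitious HI, may start hydride and alkyl shifts that end in a cyclopropylcarbinyl cation and open the cyclopropane; the iodide may also lose HI unselectively on standing. The fallback cleaves before the cyclopropane exists; it sets out from 1 and returns at 7. It passes through F1, F2 and F3 as described above. The vinyl group of F3 is then cyclopropanated with CH2N2 under Pd(OAc)2 catalysis, which should prefer the monosubstituted alkene over the isopropenyl group.

**Step 11.** Protonation of C15 of the vinylcyclopropane by TsOH at 90 °C may open the cyclopropane or move the alkene into ring A before lactonisation is complete. The fallback avoids strong acid; it sets out from 18 and returns at 20. SOCl2/pyridine at 0 °C dehydrates 18 to 19. LiOH in aqueous THF gives the keto acid F7. Ac2O/NaOAc at 70 °C closes the enol lactone through the mixed anhydride.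

**Step 12.** Direct excitation may give poor regio- and facial control (head-to-tail or syn dimers), competing unimolecular photochemistry of the dienolide and vinylcyclopropane, or oligomerisation. The fallback changes the excited state used; it sets out from 20 and returns at 21. Triplet energy transfer from thioxanthone under 405 nm light in concentrated solution would drive the dimerisation through the 1,4-biradical without exciting 20 directly.

## Further compounds

F1 | step 8 | 4-ethenyl-4,6,6-trimethylbicyclo[3.1.1]heptan-2-one (vinyl anti to the gem-dimethyl bridge) | C=C[C@]1(C)CC(=O)[C@@H]2C[C@H]1C2(C)C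
F2 | step 8 | 3-ethenyl-4-(2-iodopropan-2-yl)-3-methylcyclohexan-1-one (side chain trans to vinyl) | CC(C)(I)[C@@H]1CCC(=O)C[C@@]1(C)C=C
F3 | step 8 | 3-ethenyl-3-methyl-4-(prop-1-en-2-yl)cyclohexan-1-one (isopropenyl trans to vinyl) | CC(=C)[C@@H]1CCC(=O)C[C@@]1(C)C=C
F4 | step 8 | 7-ethenyl-7-methyl-8-(prop-1-en-2-yl)-1,4-dioxaspiro[4.5]decane | CC(=C)[C@@H]1CCC2(OCCO2)C[C@@]1(C)C=C
F5 | step 8 | 7-ethenyl-7-methyl-8-(2-methyloxiran-2-yl)-1,4-dioxaspiro[4.5]decane (epimers at the oxirane carbon) | CC1(CO1)[C@@H]2CCC3(OCCO3)C[C@@]2(C)C=C
F6 | step 8 | 8,8-(ethylenedioxy)-11,12,13-trinorlindan-4-ol (tertiary alcohol at C4, ring stereocentres as in 14) | CC1(O)[C@H]2C[C@H]2[C@@]2(C)[C@H]1CCC3(OCCO3)C2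
F0 | step 2 | none | none
F7 | step 11 | 2-[(1R,3S,5S,10S)-8-oxo-11,12,13-trinorlind-4(15)-en-7-ylidene]propanoic acid | C=C1[C@H]2C[C@H]2[C@@]2(C)[C@H]1C/C(=C(\C)C(=O)O)C(=O)C2
F0 | step 12 | none | none
A1 | alternative 1 | bis(4-methylbicyclo[3.1.0]hex-3-en-2-yl) butanedioate (ester oxygen anti to the cyclopropane CH2) | O=C(CCC(=O)O[C@H]1C=C(C)[C@@H]2C[C@H]12)O[C@H]1C=C(C)[C@@H]2C[C@H]12
A2 | alternative 1 | 2,3-bis(2-methylbicyclo[3.1.0]hex-3-en-2-yl)butanedioic acid | OC(=O)[C@H]([C@]1(C)C=C[C@H]2C[C@@H]12)[C@H](C(=O)O)[C@]1(C)C=C[C@H]2C[C@@H]12
A3 | alternative 2 | trans-3,4-bis[3-(but-2-yn-1-yl)-2-methyl-4,4-(ethylenedioxy)bicyclo[3.1.0]hexan-2-yl]cyclobutane-1,2-dione | O=C1C(=O)[C@H]([C@@]2(C)[C@@H]3C[C@@H]3C4(OCCO4)[C@@H]2CC#CC)[C@H]1[C@@]1(C)[C@@H]2C[C@@H]2C3(OCCO3)[C@@H]1CC#CC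
A4 | alternative 2 | 4,4′-bis(ethylene ketal) of the 15,15′-dinor-4,4′-dioxo analogue of 21 | C15(OCCO5)[C@H]2C[C@H]2[C@@]2(C)[C@H]1CC1=C(C)C(=O)O[C@]13[C@H]2[C@H]1[C@@]2(C)[C@@H]4C[C@@H]4C5(OCCO5)[C@@H]2CC2=C(C)C(=O)O[C@@]213
A5 | alternative 3 | 7,7-(ethylenedioxy)-11,12,13-trinor-trans-eudesm-3-en-1β-yl methanesulfonate | CC1=CC[C@@H](OS(C)(=O)=O)[C@]2(C)CCC3(OCCO3)C[C@@H]12
A6 | alternative 3 | 7,7-(ethylenedioxy)-11,12,13-trinorlind-4(15)-ene | C=C1[C@H]2C[C@H]2[C@@]2(C)[C@H]1CC3(OCCO3)CC2
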